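Target is counted here with its crystals, as a fraction of the substrate charged.

- delta: substrate 0.20 M; salt in the second phase 0.24 M; spent carrier 20 mM; the very flask that is asked about, followed so far
- flask: substrate 0.20 M; salt in the second phase 0.240 M; spent carrier 20 mM; time 12 min; volume of the second phase over the first 1.0

- delta (time / min: target / %, crystals / %): 0.417: 0, 0; 0.667: 0.5, 0; 1.00: 1.6, 0.2; 2.00: 4.8, 0; 3.00: 9.1, 0.7; 5.00: 11.6, 0.1

(standard deviation of a reading: 1 percentage point)

- how much target and crystals together there is at 12 min, in percent of the substrate charged
- concentration of target in solution at 12 min, in percent of saturation

- what is said of target includes crystals
- charges count per volume of the first phase; a concentration in a rate is the amount of a species over the volume of its own phase; every rate counts per litre of the first phase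
- crystals is a solid; its amount is given per volume of the solution
- the earlier runs hold the two phases in the same ratio of volumes as the flask asked about

1. End state: salt is charged at 1.20 equivalents, so substrate is the limiting reagent. The next question is the speed of approach.

2. First estimate: spent carrier is 10.0% of the substrate charge and is taken as a catalyst that turns over without loss, so substrate left should fall exponentially. The readings at 1.00 min and 5.00 min give the carrier constant, 0.0268 /min: the pseudo-first-order loss of substrate, taken as proportional to the carrier charge. Carried back, the line starts at 0.398 min. By my reckoning, substrate left at 12 min is 73.3%, so, if the substrate lost is taken as target, target is 26.7%.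

3. Objection: two readings carry the scatter, which reaches 12 min as about 3.9 percentage points. That conversion also draws 22.3% of the salt charge, so if the rate follows salt, the estimate leans high. The estimate stands, with that margin on it.

4. Objection: crystals stay within scatter of zero up to 11.6% of target, so these readings give no saturation, and I put no number on it.

5. The forecast, a little below my figure, says 26% and 90% of saturation, the latter with the words “this is largely a guess”.

6. The flask gives 25.8% and 84.5% of saturation.

    spent carrier + salt in the second phase ⇌ fresh carrier + spent salt in the second phase (K = 0.420, k = 0.0630 /M/s)
    substrate + fresh carrier → target + spent carrier (k = 0.0490 /M/s)
    crystals ⇌ target, rate k3*(cs3 - [target]) while solid is left; crystals form when [target] > cs3 (solubility = 0.0610 M, k = 0.0340 /s)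
    target → over-reaction product (k = 1.60 × 10⁻⁴ /s)

At 4.22 min in this flask, fresh carrier has a half-life of 1.3 min against substrate, far shorter than the 23 min of substrate by the same step. Fresh carrier stands at 47.7% of the catalyst at 6.00 min and 40.8% at 12.0 min, and the carrier constant's 73.3% of substrate left stands beside the flask's 72.6%.

In the neighbour flask with 0.080 M of spent carrier, the constant scales to 0.107 /min, which leaves 28.9% of the substrate. That flask computes to 42.7% left, with fresh carrier at 22.5% of its catalyst against 40.8% in the first flask.

The data were computed from invented constants; the scatter is artificial.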